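## The problem

Astepyrazinoxide (22) is two heteroaromatic units joined by one methylene group. One is a 1H-indole substituted at C3 and carrying a 3-methylbut-2-enyl (prenyl) chain at C7. The other is a fully substituted pyrazin-2(1H)-one with OH on N1, methyl on C3, methoxy on C5 and the indolylmethyl arm on C6. There is no stereocentre, so the difficulties are regiochemistry and functional-group tolerance.

- **Indole C7.** Electrophiles attack an indole at C3, then N1 and C2, so the prenyl group has to sit on its carbon before the indole nucleus exists.
- **Prenyl group.** The alkene does not survive ozone, peracids, catalytic hydrogenation or strong protic and Lewis acids. Once the ring is aromatic its CH2 is both benzylic and allylic and open to hydride abstraction.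
- **N1–OH.** This is a cyclic hydroxamic acid. The N–O bond is cut by hydrogenolysis and dissolving metals and the free acid binds metal ions, so it must stay protected to the end and be released without hydrogen or a hard Lewis acid.
- **Pyrazinone.** The ring is at the oxidation level of a dehydrogenated diketopiperazine with one lactam as a methyl lactim ether. Methylation must go to O5 and not N4, and two hydrogens must be removed while nothing oxidizable is attached.
- **Enabling feature.** N1 of the indole is flanked by C7a and C2, and C7a–C3a–C3–C2 is a four-carbon chain. If C7a is the carbonyl carbon of a cyclohexanone (C4–C7 saturated) and C2 an aldehyde, C7 is an enolizable α-carbon that takes the prenyl group by alkylation, and ammonia closes the pyrrole ring on the 1,4-keto aldehyde.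

## Retrosynthesis

**22 from 21 (O–allyl bond).** The hydroxamic acid is unveiled last. In 21 it is an O-allyl ether, cleaved by Pd(PPh3)4 and morpholine. The prenyl group has no leaving group and is inert, and the N–O bond, lactim ether and indole are not touched. A benzyl ether would need hydrogenolysis (prenyl alkene, N–O bond) or a boron trihalide (prenyl alkene, indole), so allyl is preferred.

**21 from 9 and 20 (indole C3–CH2 bond).** C3 is the innate nucleophilic carbon of 7-prenylindole 9. Bromide 20 is a benzylic-type electrophile whose CH2 is conjugated to the C5 methoxy group. Cutting on the other side of the methylene would need a nucleophilic pyrazinone C6 or an unstable 3-(halomethyl)indole. The cut leaves a C13 indole and a C10 heterocycle, and every oxidation and methylation of the heterocycle is finished before the prenylindole is attached. The forward reaction must choose C3 over N1 and avoid strong acid.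

**9 from 8 (four hydrogens, no skeletal bond).** The benzene ring is carried as a saturated carbocycle and aromatized with DDQ. The pyrrole ring of tetrahydroindole 8 activates C4–H and C7–H for hydride abstraction. The forward step must stop before the prenyl CH2 is attacked.

**8 from 7 (N1–C7a and N1–C2; key disconnection).** Removing the nitrogen from the pyrrole ring leaves keto aldehyde 7. Cutting C3–C3a or starting from a benzene derivative would bring back the C7 regiochemistry problem as an ortho-prenylated arene. Here the problem becomes the α-alkylation of a ketone. The forward reaction needs ammonia to condense twice without the keto aldehyde closing to a furan or self-condensing.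

**7 from 6, 6 from 3 and 4, 3 from 1 (C7–prenyl bond).** The prenyl group enters by alkylating the kinetic enolate of ketone 3 with prenyl bromide 4 at the unsubstituted α-carbon. The aldehyde is a dimethyl acetal during this step because it cannot coexist with an amide base. The acetal comes from commercial 2-allylcyclohexanone 1 by ozonolysis, which must precede the arrival of the prenyl alkene. Hydrolysis of 6 then gives 7.

**20 from 19 from 18 (functional-group changes at the C6 carbon).** The bromide comes from alcohol 19 and this from ester 18. The ester serves as the one-carbon handle and needs no protecting group.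

**18 from 17 from 16 (two hydrogens; O-methyl).** Pyrazinone 18 is the dehydrogenation product of lactim ether 17, which comes from diketopiperazine 16 by O-methylation of its only N–H lactam with an oxonium salt. The hydroxamate nitrogen has no hydrogen, so the methyl group can only end on O5. The ester makes the adjacent C–H acidic, which eases dehydrogenation.

**16 from 14, 14 from 12 and 13, 12 from 10 and 11.** Ring closure is a lactamization of the alanine nitrogen onto one ester of malonate 14. The other ester stays as the handle. 14 is the N-alkylation product of O-allyl hydroxamate 12 with diethyl bromomalonate 13, and 12 is the amide of Boc-L-alanine 10 with O-allylhydroxylamine hydrochloride 11. All four building blocks are commercial.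

## Roads not taken

**Alternative 1:** Ugi-type assembly of the acyclic pyrazinone precursor.
- Cut: C5–C6 and N1–C2 of the future pyrazinone.
- Forward key step: ZnCl2 activates the O-benzyl oxime ether A1 of an N-Boc indol-3-ylacetaldehyde. The isocyanide A3 adds, pyruvic acid A2 traps the nitrilium ion, and Mumm acyl transfer places the pyruvoyl group on the N-benzyloxy nitrogen to give the racemic adduct A4. No ring closes.
- Merits: every atom of the heterocycle arrives in one step at the correct oxidation level, so no dehydrogenation is needed, and the racemic centre of A4 becomes sp2.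
- Weak points:
  - Oxime ethers are poor imine components and the N-alkoxy nitrogen is a reluctant acyl acceptor in the Mumm step.
  - The 2-nitrobenzyl amide has to be cut before the amide nitrogen can condense with the ketone.
  - The resulting 5-hydroxypyrazinone must be methylated on oxygen and not on N4, with the prenylindole already in the molecule.
  - Benzyl and Boc removal follow.
  - A1 rests on a labile indol-3-ylacetaldehyde and on a 7-prenylindole, whose origin this road does not address.
- Comparison: for the heterocycle alone this road is shorter than the seven steps from 10 to 20. The chosen plan solves the C7 problem by enolate chemistry, keeps methylation and oxidation of the heterocycle away from the prenylindole, and joins the halves in one mild step.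

**Alternative 2:** Rhodium-catalysed cyclotrimerization to a 7-prenylindoline.
- Cut: C3a–C7a, C4–C5 and C6–C7 of the benzene ring.
- Forward key step: RhCl(PPh3)3 joins the two alkynes of the N-tosyl ynamide diyne A5 with acetylene A6, closing the benzene ring and the fused five-membered nitrogen ring together, to give 7-prenyl-1-tosylindoline A7.
- Merits: the prenyl position is fixed by the substitution of the ynamide alkyne. The benzene ring is born aromatic, so no C–H oxidation of a carbocycle next to the prenyl group is needed. The sequence to A7 is short.
- Weak points: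
  - A5 holds a skipped enyne whose CH2 is propargylic and allylic and prone to isomerize during N-alkynylation and under rhodium.
  - A6 must be in excess to suppress self-trimerization of A5, and the alkene can enter enyne pathways.
  - A7 must still be oxidized to the indole and freed from the sulfonyl group before the electron-rich nucleus needed for C3 alkylation is in hand.
- Comparison: in regiochemical certainty the two roads are equal, and this road is better in avoiding the quinone dehydrogenation of step 5. The chosen plan uses bulk reagents, no gaseous alkyne and no rhodium, and delivers the N–H indole 9 directly. The endgame from 9 would be the same on either road.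

**Alternative 3:** Cyclodehydration of a pyruvamide to an alkylidene piperazinedione.
- Cut: N1–C6 of the heterocycle.
- Forward key step: TsOH in toluene makes the hydroxamate N–H of the N-(indolylpyruvoyl)alanine O-benzylhydroxamate A8 add to the ketone and lose water, giving the (3S,6Z)-alkylidene piperazinedione A9. O-methylation and tautomerization would then aromatize the ring.
- Merits: this is the most direct way to the heterocycle. The ring is at the right oxidation level without an oxidant, and cyclodehydration of pyruvoyl amino acid hydroxamates is a well-established reaction type.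
- Weak points:
  - Hot sulfonic acid acts on a molecule that already holds the prenyl alkene and a free indole.
  - The methylation must choose O5 over N4 and the indole nitrogen.
  - The benzyl group must be removed last beside the prenyl group.
  - A8 presupposes a 3-functionalized 7-prenylindole whose synthesis is left open.
- Comparison: for the pyrazinone this road is clearly shorter than the chosen fragment synthesis. The chosen plan supplies the indole that this road takes for granted and exposes the prenylindole to only two mild steps. An indole such as 9 could in principle feed this road as well.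

Key step: step 4

Remark on the chemistry: 22 has no stereocentre. Compounds 6, 7 and 8 are handled as racemic or diastereomeric mixtures, and the configuration of 10 is lost in step 10, so the descriptors of 12–17 are bookkeeping only.

## Route

Step 1
Reactants: 1 2-allylcyclohexan-1-one
Product: 3 2-(2,2-dimethoxyethyl)cyclohexan-1-one, via (2-oxocyclohexyl)acetaldehyde 2 (not isolated)
Conditions: O3, CH2Cl2/MeOH, −78 °C; Me2S, −78 °C → rt; then HC(OMe)3, CeCl3·7H2O (cat.), rt
Reagents that add atoms: ozone, O=[O+][O-] (aldehyde oxygen of 2); trimethyl orthoformate, COC(OC)OC, in methanol, CO (the two methoxy groups of 3)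
Why: Ozonolysis with reductive work-up cleaves the only alkene to keto aldehyde 2; CeCl3-catalysed acetalization with the orthoformate in methanol is selective for the aldehyde over the α-branched ketone, so the aldehyde is masked before the enolate step.

Step 2
Reactants: 3 2-(2,2-dimethoxyethyl)cyclohexan-1-one; 4 prenyl bromide (1-bromo-3-methylbut-2-ene)
Product: 6 2-(2,2-dimethoxyethyl)-6-(3-methylbut-2-en-1-yl)cyclohexan-1-one (mixture of diastereomers), via lithium enolate 5 (not isolated)
Conditions: LiN(iPr)2, THF, −78 °C; then 4, −78 → −20 °C
Reagents that add atoms: none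
Why: Kinetic deprotonation of a 2-substituted cyclohexanone by the hindered lithium amide takes the proton of the unsubstituted α-carbon, and the less substituted enolate 5 is alkylated by the allylic bromide at its primary carbon (SN2) before the enolates equilibrate. The new stereocentre is not controlled and need not be, since it is lost in step 5.

Step 3
Reactants: 6 2-(2,2-dimethoxyethyl)-6-(3-methylbut-2-en-1-yl)cyclohexan-1-one
Product: 7 2-[3-(3-methylbut-2-en-1-yl)-2-oxocyclohexyl]acetaldehyde (mixture of diastereomers, used crude)
Conditions: 1 M aq. HCl, THF, 0 °C → rt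
Reagents that add atoms: water, O
Why: Acid-catalysed hydrolysis of a dimethyl acetal; dilute acid at or below room temperature should not hydrate the trisubstituted alkene or dehydrate the 1,4-keto aldehyde to a furan.

Step 4
Reactants: 7 2-[3-(3-methylbut-2-en-1-yl)-2-oxocyclohexyl]acetaldehyde
Product: 8 7-(3-methylbut-2-en-1-yl)-4,5,6,7-tetrahydro-1H-indole (racemic)
Conditions: NH4OAc (excess), AcOH, 50 °C, argon
Reagents that add atoms: ammonium acetate, CC(=O)[O-].[NH4+] (nitrogen N1)
Why: Paal–Knorr pyrrole synthesis on a 1,4-keto aldehyde. Ammonia from NH4OAc adds first to the more electrophilic aldehyde to give a hemiaminal or imine, whose nitrogen then attacks the ring ketone in a 5-exo-trig closure of the five-membered ring; two acid-catalysed dehydrations give the aromatic pyrrole, so that N1–C2 and N1–C7a are formed. The closest known reaction type is the ammonium acetate condensation of 2-(2-oxoethyl)cyclohexanones to 4,5,6,7-tetrahydroindoles. No stereocentre is created: the α-carbon that carried the side chain becomes sp2 (C3a), both diastereomers of 7 converge on racemic 8, and its one sp3 centre (C7) disappears in step 5. The step needs chemoselectivity for the pyrrole over furan formation and over aldol self-condensation; the large excess of the nitrogen source in buffered acetic acid and the intramolecular second C–N bond formation should secure it. The prenyl alkene should be a spectator because no acid stronger than acetic acid is present. The position of the prenyl group (C7) was fixed by the site of enolization in step 2 and cannot change here.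

Step 5
Reactants: 8 7-(3-methylbut-2-en-1-yl)-4,5,6,7-tetrahydro-1H-indole
Product: 9 7-(3-methylbut-2-en-1-yl)-1H-indole (7-prenylindole)
Conditions: DDQ (2.1 equiv), 1,4-dioxane, rt, argon
Reagents that add atoms: none
Why: Quinone dehydrogenation of a 4,5,6,7-tetrahydroindole: DDQ abstracts hydride from C4 or C7, which the pyrrole ring activates, and proton loss followed by a second hydride abstraction and proton loss gives the benzene ring. Two equivalents at room temperature are meant to stop the reaction before the benzylic-allylic CH2 of the product is attacked.

Step 6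
Reactants: 10 N-Boc-L-alanine; 11 O-allylhydroxylamine hydrochloride
Product: 12 tert-butyl N-[(2S)-1-(allyloxyamino)-1-oxopropan-2-yl]carbamate
Conditions: EDC·HCl, HOBt, N-methylmorpholine, CH2Cl2, 0 °C → rt
Reagents that add atoms: none
Why: Carbodiimide amide coupling of a urethane-protected amino acid with an O-alkylhydroxylamine, a standard route to O-protected hydroxamates.

Step 7
Reactants: 12 tert-butyl N-[(2S)-1-(allyloxyamino)-1-oxopropan-2-yl]carbamate; 13 diethyl 2-bromomalonate
Product: 14 diethyl 2-[(allyloxy){(2S)-2-[(tert-butoxycarbonyl)amino]propanoyl}amino]malonate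
Conditions: K2CO3, DMF, 0 °C → rt
Reagents that add atoms: none
Why: N-Alkylation of an O-alkyl hydroxamate with an α-halo ester: the hydroxamate N–H is the most acidic proton, and its anion displaces bromide from the activated bromo diester (SN2). The carbamate N–H is not deprotonated by carbonate.

Step 8
Reactants: 14 diethyl 2-[(allyloxy){(2S)-2-[(tert-butoxycarbonyl)amino]propanoyl}amino]malonate
Product: 16 ethyl (5S)-1-(allyloxy)-5-methyl-3,6-dioxopiperazine-2-carboxylate (mixture at C2), via aminoacyl malonate trifluoroacetate 15 (not isolated)
Conditions: TFA, CH2Cl2, 0 °C → rt; concentrate; then sat. aq. NaHCO3, EtOAc, rt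
Reagents that add atoms: none
Why: Acidolysis of the Boc group, then lactamization of the freed amine onto one of the two equivalent esters (6-exo-trig), which the cis-like geometry of the N,N-disubstituted hydroxamate favours. Only bicarbonate is used, because a stronger base could expel allyl alcohol from the anion at the acidic C2–H.

Step 9
Reactants: 16 ethyl (5S)-1-(allyloxy)-5-methyl-3,6-dioxopiperazine-2-carboxylate
Product: 17 ethyl (5S)-1-(allyloxy)-3-methoxy-5-methyl-6-oxo-1,2,5,6-tetrahydropyrazine-2-carboxylate
Conditions: Me3OBF4, CH2Cl2, rt; cold aq. NaHCO3 work-up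
Reagents that add atoms: trimethyloxonium tetrafluoroborate, C[O+](C)C.F[B-](F)(F)F
Why: Lactim ether formation by O-alkylation of a secondary lactam with a trialkyloxonium salt. The oxygen of the N–H lactam is the most nucleophilic site and the hydroxamate nitrogen has no hydrogen to lose, so the methyl group is placed on O and not on N4.

Step 10
Reactants: 17 ethyl (5S)-1-(allyloxy)-3-methoxy-5-methyl-6-oxo-1,2,5,6-tetrahydropyrazine-2-carboxylate
Product: 18 ethyl 1-(allyloxy)-3-methoxy-5-methyl-6-oxo-1,6-dihydropyrazine-2-carboxylate
Conditions: DDQ (1.1 equiv), toluene, rt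
Reagents that add atoms: none
Why: Dehydrogenation of a dihydropyrazinone lactim ether to the pyrazinone with DDQ, as used to aromatize lactim ethers of diketopiperazines. The ester-activated C–H makes the enamine tautomer accessible, and the gain of the aromatic pyrazinone drives the reaction; both sp3 centres vanish.

Step 11
Reactants: 18 ethyl 1-(allyloxy)-3-methoxy-5-methyl-6-oxo-1,6-dihydropyrazine-2-carboxylate
Product: 19 1-(allyloxy)-6-(hydroxymethyl)-5-methoxy-3-methylpyrazin-2(1H)-one
Conditions: iBu2AlH (2.5 equiv), CH2Cl2, −78 °C; aq. KNaC4H4O6 work-up
Reagents that add atoms: none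
Why: Low-temperature reduction of an ester to the primary alcohol with a dialkylaluminium hydride. The ester is the only carbonyl outside the heteroaromatic ring, and the ring carbonyl is deactivated by conjugation.

Step 12
Reactants: 19 1-(allyloxy)-6-(hydroxymethyl)-5-methoxy-3-methylpyrazin-2(1H)-one
Product: 20 1-(allyloxy)-6-(bromomethyl)-5-methoxy-3-methylpyrazin-2(1H)-one
Conditions: CBr4, PPh3, CH2Cl2, 0 °C
Reagents that add atoms: carbon tetrabromide, BrC(Br)(Br)Br
Why: Appel reaction of a primary benzylic-type alcohol under neutral conditions; the allyl ether and the lactim ether are not affected. The bromide is used without storage.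

Step 13
Reactants: 9 7-(3-methylbut-2-en-1-yl)-1H-indole; 20 1-(allyloxy)-6-(bromomethyl)-5-methoxy-3-methylpyrazin-2(1H)-one
Product: 21 1-(allyloxy)-5-methoxy-3-methyl-6-{[7-(3-methylbut-2-en-1-yl)-1H-indol-3-yl]methyl}pyrazin-2(1H)-one
Conditions: Zn(OTf)2, iPr2NEt, toluene, rt
Reagents that add atoms: none
Why: Friedel–Crafts-type C3 alkylation of an N-unprotected indole with a benzylic-type bromide, mediated by Zn(OTf)2 and a tertiary amine. The zinc indolide reacts at C3, and the amine takes up HBr, so neither N-alkylation nor acid damage to the prenyl group is expected.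

Step 14
Reactants: 21 1-(allyloxy)-5-methoxy-3-methyl-6-{[7-(3-methylbut-2-en-1-yl)-1H-indol-3-yl]methyl}pyrazin-2(1H)-one
Product: 22 astepyrazinoxide, 1-hydroxy-5-methoxy-3-methyl-6-{[7-(3-methylbut-2-en-1-yl)-1H-indol-3-yl]methyl}pyrazin-2(1H)-one
Conditions: Pd(PPh3)4 (5 mol%), morpholine, THF, rt
Reagents that add atoms: none
Why: Tsuji–Trost-type deallylation of an O-allyl hydroxamate: zerovalent palladium ionizes the allyl group with the hydroxamate as leaving group, and morpholine traps the allyl fragment. The prenyl group has no leaving group, and the N–O bond, lactim ether and indole are not touched.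

## Compound list

1 | 2-allylcyclohexan-1-one (racemic) | C=CCC1CCCCC1=O | starting material
2 | (2-oxocyclohexyl)acetaldehyde | O=CCC1CCCCC1=O | intermediate (not isolated)
3 | 2-(2,2-dimethoxyethyl)cyclohexan-1-one | COC(CC1CCCCC1=O)OC | intermediate
4 | prenyl bromide (1-bromo-3-methylbut-2-ene) | CC(C)=CCBr | starting material
5 | lithium 6-(2,2-dimethoxyethyl)cyclohex-1-en-1-olate | [Li+].[O-]C1=CCCCC1CC(OC)OC | intermediate (not isolated)
6 | 2-(2,2-dimethoxyethyl)-6-(3-methylbut-2-en-1-yl)cyclohexan-1-one (mixture of diastereomers) | COC(CC1CCCC(CC=C(C)C)C1=O)OC | intermediate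
7 | 2-[3-(3-methylbut-2-en-1-yl)-2-oxocyclohexyl]acetaldehyde (mixture of diastereomers) | O=CCC1CCCC(CC=C(C)C)C1=O | intermediate
8 | 7-(3-methylbut-2-en-1-yl)-4,5,6,7-tetrahydro-1H-indole (racemic) | CC(C)=CCC1CCCc2cc[nH]c21 | intermediate
9 | 7-(3-methylbut-2-en-1-yl)-1H-indole | CC(C)=CCc1cccc2cc[nH]c12 | intermediate
10 | N-Boc-L-alanine | C[C@H](NC(=O)OC(C)(C)C)C(=O)O | starting material
11 | O-allylhydroxylamine hydrochloride | C=CCON.Cl | starting material
12 | tert-butyl N-[(2S)-1-(allyloxyamino)-1-oxopropan-2-yl]carbamate | C[C@H](NC(=O)OC(C)(C)C)C(=O)NOCC=C | intermediate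
13 | diethyl 2-bromomalonate | CCOC(=O)C(Br)C(=O)OCC | starting material
14 | diethyl 2-[(allyloxy){(2S)-2-[(tert-butoxycarbonyl)amino]propanoyl}amino]malonate | C[C@H](NC(=O)OC(C)(C)C)C(=O)N(OCC=C)C(C(=O)OCC)C(=O)OCC | intermediate
15 | diethyl 2-{(allyloxy)[(2S)-2-aminopropanoyl]amino}malonate trifluoroacetate | C[C@H](N)C(=O)N(OCC=C)C(C(=O)OCC)C(=O)OCC.OC(=O)C(F)(F)F | intermediate (not isolated)
16 | ethyl (5S)-1-(allyloxy)-5-methyl-3,6-dioxopiperazine-2-carboxylate (mixture at C2) | CCOC(=O)C1N(OCC=C)C(=O)[C@H](C)NC1=O | intermediate
17 | ethyl (5S)-1-(allyloxy)-3-methoxy-5-methyl-6-oxo-1,2,5,6-tetrahydropyrazine-2-carboxylate (mixture at C2) | CCOC(=O)C1N(OCC=C)C(=O)[C@H](C)N=C1OC | intermediate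
18 | ethyl 1-(allyloxy)-3-methoxy-5-methyl-6-oxo-1,6-dihydropyrazine-2-carboxylate | CCOC(=O)c1c(OC)nc(C)c(=O)n1OCC=C | intermediate
19 | 1-(allyloxy)-6-(hydroxymethyl)-5-methoxy-3-methylpyrazin-2(1H)-one | COc1nc(C)c(=O)n(OCC=C)c1CO | intermediate
20 | 1-(allyloxy)-6-(bromomethyl)-5-methoxy-3-methylpyrazin-2(1H)-one | COc1nc(C)c(=O)n(OCC=C)c1CBr | intermediate
21 | 1-(allyloxy)-5-methoxy-3-methyl-6-{[7-(3-methylbut-2-en-1-yl)-1H-indol-3-yl]methyl}pyrazin-2(1H)-one | COc1nc(C)c(=O)n(OCC=C)c1Cc1c[nH]c2c(CC=C(C)C)cccc12 | intermediate
22 | astepyrazinoxide | COc1nc(C)c(=O)n(O)c1Cc1c[nH]c2c(CC=C(C)C)cccc12 | target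

## Step count and least certain steps

Total: 14 steps. Longest linear sequence: 9 steps (steps 6 to 14, from 10). The indole branch (steps 1 to 5) joins at step 13.

**Step 4 (key step).**
- Most likely failure: the keto aldehyde is consumed by acid-promoted cyclodehydration to the furan or by aldol-type self-condensation before ammonia is taken up twice, and the N-unsubstituted, electron-rich pyrrole is degraded by air and acid during the reaction.
- Fallback: it sets out from 7 and returns at 9.
  - 7 is condensed with a primary amine, 2-(phenylsulfonyl)ethanamine, under mild Paal–Knorr conditions (cat. AcOH, EtOH, rt) to give 1-[2-(phenylsulfonyl)ethyl]-7-(3-methylbut-2-en-1-yl)-4,5,6,7-tetrahydro-1H-indole F1.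
  - Primary amines condense faster and more cleanly than ammonia, and the N-alkyl pyrrole is more robust.
  - DDQ then gives 1-[2-(phenylsulfonyl)ethyl]-7-(3-methylbut-2-en-1-yl)-1H-indole F2.
  - tBuOK in THF removes the N-substituent by retro-Michael loss of phenyl vinyl sulfone and gives 9.

**Step 5.**
- Most likely failure: over-oxidation by hydride abstraction from the benzylic-allylic CH2 of the prenyl group once the ring is aromatic, and adduct formation between the quinone and the unprotected electron-rich pyrrole.
- Fallback: it sets out from 8 and returns at 9.
  - N-Sulfonylation (NaH, TsCl, THF) gives 7-(3-methylbut-2-en-1-yl)-1-tosyl-4,5,6,7-tetrahydro-1H-indole F3, whose deactivated pyrrole no longer couples with the quinone.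
  - Dehydrogenation with DDQ in warm toluene gives 7-(3-methylbut-2-en-1-yl)-1-tosyl-1H-indole F4. The sulfonyl group also lowers the hydride-donor ability of the prenyl CH2.
  - KOH in MeOH/THF removes the sulfonyl group and gives 9.

**Step 7.**
- Most likely failure: alkylation of the ambident hydroxamate anion at the carbonyl oxygen, and base-induced loss of allyl alcohol across the N–C bond from the deprotonated malonate product.
- Fallback: it reverses the order of bond formation, sets out from 11, 13 and 10, and returns at 14.
  - O-Allylhydroxylamine freed from 11 is alkylated on nitrogen by 13 (Et3N, MeCN) to give diethyl 2-[(allyloxy)amino]malonate F5.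
  - 10 is converted with cyanuric fluoride and pyridine into N-Boc-L-alanyl fluoride F6, an acylating agent known to reach hindered, weakly basic amines.
  - F5 and F6 with iPr2NEt give 14 without an anionic malonate being formed.

**Step 11.**
- Most likely failure: hydride addition to the ring (the N-alkoxy lactam carbonyl or the C=N bond) in competition with the vinylogous, deactivated ester, or reduction beyond the alcohol.
- Fallback: it sets out from 18 and returns at 19.
  - Saponification (LiOH, THF/H2O, 0 °C) gives 1-(allyloxy)-3-methoxy-5-methyl-6-oxo-1,6-dihydropyrazine-2-carboxylic acid F7.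
  - Isobutyl chloroformate and N-methylmorpholine give the isobutyl carbonic mixed anhydride F8.
  - NaBH4 in THF/H2O at 0 °C reduces this activated carboxyl selectively to 19.

**Step 13.**
- Most likely failure: alkylation at the indole nitrogen or twice at C3 (3,3-disubstituted indolenine), and decomposition of the ionizable bromide before the indole intercepts it.
- Fallback: it changes the electrophile from halide to aldehyde, sets out from 19 and returns at 21.
  - MnO2 in CH2Cl2 gives 1-(allyloxy)-3-methoxy-5-methyl-6-oxo-1,6-dihydropyrazine-2-carbaldehyde F9.
  - Base-mediated hydroxyalkylation of 9 with F9 (K2CO3, MeOH) gives {1-(allyloxy)-3-methoxy-5-methyl-6-oxo-1,6-dihydropyrazin-2-yl}[7-(3-methylbut-2-en-1-yl)-1H-indol-3-yl]methanol F10.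
  - NaBH4 in warm EtOH removes the indol-3-yl carbinol oxygen through the 3-alkylidene-3H-indole and gives 21. No acid is present that could harm the prenyl group.

## Further compounds

F1 | step 4 | 1-[2-(phenylsulfonyl)ethyl]-7-(3-methylbut-2-en-1-yl)-4,5,6,7-tetrahydro-1H-indole | CC(C)=CCC1CCCc2ccn(CCS(=O)(=O)c3ccccc3)c21
F2 | step 4 | 1-[2-(phenylsulfonyl)ethyl]-7-(3-methylbut-2-en-1-yl)-1H-indole | CC(C)=CCc1cccc2ccn(CCS(=O)(=O)c3ccccc3)c12
F3 | step 5 | 7-(3-methylbut-2-en-1-yl)-1-tosyl-4,5,6,7-tetrahydro-1H-indole | CC(C)=CCC1CCCc2ccn(S(=O)(=O)c3ccc(C)cc3)c21
F4 | step 5 | 7-(3-methylbut-2-en-1-yl)-1-tosyl-1H-indole | CC(C)=CCc1cccc2ccn(S(=O)(=O)c3ccc(C)cc3)c12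
F5 | step 7 | diethyl 2-[(allyloxy)amino]malonate | CCOC(=O)C(NOCC=C)C(=O)OCC
F6 | step 7 | N-Boc-L-alanyl fluoride | C[C@H](NC(=O)OC(C)(C)C)C(F)=O
F7 | step 11 | 1-(allyloxy)-3-methoxy-5-methyl-6-oxo-1,6-dihydropyrazine-2-carboxylic acid | O=C(O)c1c(OC)nc(C)c(=O)n1OCC=C
F8 | step 11 | isobutyl carbonic anhydride of F7 | CC(C)COC(=O)OC(=O)c1c(OC)nc(C)c(=O)n1OCC=C
F9 | step 13 | 1-(allyloxy)-3-methoxy-5-methyl-6-oxo-1,6-dihydropyrazine-2-carbaldehyde | O=Cc1c(OC)nc(C)c(=O)n1OCC=C
F10 | step 13 | {1-(allyloxy)-3-methoxy-5-methyl-6-oxo-1,6-dihydropyrazin-2-yl}[7-(3-methylbut-2-en-1-yl)-1H-indol-3-yl]methanol (racemic) | COc1nc(C)c(=O)n(OCC=C)c1C(O)c1c[nH]c2c(CC=C(C)C)cccc12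
A1 | alternative 1 | tert-butyl 3-[2-(benzyloxyimino)ethyl]-7-(3-methylbut-2-en-1-yl)indole-1-carboxylate | CC(C)=CCc1cccc2c(CC=NOCc3ccccc3)cn(C(=O)OC(C)(C)C)c12
A2 | alternative 1 | pyruvic acid | CC(=O)C(=O)O
A3 | alternative 1 | 2-nitrobenzyl isocyanide | [C-]#[N+]Cc1ccccc1[N+](=O)[O-]
A4 | alternative 1 | racemic N-benzyloxy-N-pyruvoyl α-amino amide (Ugi adduct) | CC(=O)C(=O)N(OCc1ccccc1)C(Cc1cn(C(=O)OC(C)(C)C)c2c(CC=C(C)C)cccc12)C(=O)NCc1ccccc1[N+](=O)[O-]
A5 | alternative 2 | N-(but-3-yn-1-yl)-4-methyl-N-(5-methylhex-4-en-1-yn-1-yl)benzenesulfonamide | C#CCCN(C#CCC=C(C)C)S(=O)(=O)c1ccc(C)cc1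
A6 | alternative 2 | acetylene | C#C
A7 | alternative 2 | 7-(3-methylbut-2-en-1-yl)-1-tosylindoline | CC(C)=CCc1cccc2c1N(S(=O)(=O)c1ccc(C)cc1)CC2
A8 | alternative 3 | (2S)-N-(benzyloxy)-2-{3-[7-(3-methylbut-2-en-1-yl)-1H-indol-3-yl]-2-oxopropanamido}propanamide | C[C@H](NC(=O)C(=O)Cc1c[nH]c2c(CC=C(C)C)cccc12)C(=O)NOCc1ccccc1
A9 | alternative 3 | (3S,6Z)-1-(benzyloxy)-3-methyl-6-{[7-(3-methylbut-2-en-1-yl)-1H-indol-3-yl]methylidene}piperazine-2,5-dione | C[C@@H]1NC(=O)/C(=C/c2c[nH]c3c(CC=C(C)C)cccc23)N(OCc2ccccc2)C1=O
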